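**Plan**
Labels: ring A is the resorcinol ring fused to the dihydrofuran, ring B the other benzo ring of the cycloheptadiene, rings C and D the 4-hydroxyphenyl groups on furan C-2 (C-g) and on C-d, ring E the formylphenol on C-a; C-f is furan C-3.
Enabling feature: C-f is at once C-3 of a trans-2-(4-hydroxyphenyl)-3-aryl-2,3-dihydrobenzofuran built on ring A and a member of the seven-membered ring, so its bond to the ortho carbon of ring A and the C-g–O bond are the two bonds that phenol oxidation of a 4-hydroxystilbene beside a free resorcinol makes.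
Retrosynthesis: ring E CHO and four hydroxyls back to CO2Me and OMe; then C-f–C(ortho, ring A) and C-g–O together, opening both rings to a tetraarylethane with the stilbene on ring B; then C-f–ring B (Heck), C-d–ring B (Friedel–Crafts), C-a–ring A and C-a–ring E (two ketone α-arylations).
Forward: the open-chain tetraarylethane is assembled first (steps 1–7), one oxidation closes the cycloheptadiene and the dihydrofuran (step 8), and ester-to-aldehyde adjustment and demethylation finish (steps 9–11).
Stereochemistry: C-a from a catalyst-controlled transfer hydrogenation with dynamic kinetic resolution (its carbinol partner is then ionised), C-d by 1,2-induction from C-a, C-f and C-g by substrate control in the ring-closing step.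

Key step: step 8

Remark on the chemistry: the minor C-a epimer from step 4 and the minor C-d epimer or regioisomer from step 5 are assumed separable by chromatography; ethane locants 1 and 2 in the names are C-a and C-d.

Step 1
Reactants: 1 5-bromoresorcinol
Product: 2 1-bromo-3,5-bis(triisopropylsilyloxy)benzene
Conditions: TIPSCl (2.3 equiv), imidazole, DMF, 0 °C to rt
Reagents that add atoms: triisopropylsilyl chloride, CC(C)[Si](Cl)(C(C)C)C(C)C
Why: Imidazole-promoted silylation of both phenols (silyl ether protection) gives a ring A bromide whose oxygens should withstand the mild bases, the acid and the palladium steps ahead and still fall to fluoride.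

Step 2
Reactants: 3 4′-methoxyacetophenone (2 equiv); 4 methyl 3-bromo-4-methoxybenzoate
Product: 5 methyl 4-methoxy-3-[2-(4-methoxyphenyl)-2-oxoethyl]benzoate
Conditions: Pd2(dba)3 (1.5 mol %), Xantphos (3.6 mol %), K3PO4, toluene, 80 °C
Reagents that add atoms: none
Why: Palladium-catalysed α-arylation of a methyl ketone enolate, run with the mild base K3PO4 so that the methyl ester survives, while the ortho-methoxy group of 4 and the excess of 3 should hold the reaction at monoarylation.

Step 3
Reactants: 5 methyl 4-methoxy-3-[2-(4-methoxyphenyl)-2-oxoethyl]benzoate; 2 1-bromo-3,5-bis(triisopropylsilyloxy)benzene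
Product: 6 methyl 3-[1-[3,5-bis(triisopropylsilyloxy)phenyl]-2-(4-methoxyphenyl)-2-oxoethyl]-4-methoxybenzoate (racemic; C-a labile)
Conditions: Pd(OAc)2 (3 mol %), XPhos (6 mol %), K3PO4, toluene, 100 °C
Reagents that add atoms: none
Why: A second palladium-catalysed enolate arylation at the doubly activated methylene of the deoxybenzoin puts ring A on C-a; the hindered product has no further reactive site, and its enolisable C-a centre is left racemic on purpose for step 4.

Step 4
Reactants: 6 methyl 3-[1-[3,5-bis(triisopropylsilyloxy)phenyl]-2-(4-methoxyphenyl)-2-oxoethyl]-4-methoxybenzoate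
Product: 7 methyl 3-[(1R,2R)-1-[3,5-bis(triisopropylsilyloxy)phenyl]-2-hydroxy-2-(4-methoxyphenyl)ethyl]-4-methoxybenzoate
Conditions: RuCl(p-cymene)[(R,R)-TsDPEN] (2 mol %), HCO2H/Et3N (5:2), EtOAc, 40 °C; chromatography
Reagents that add atoms: none
Why: Noyori–Ikariya asymmetric transfer hydrogenation with dynamic kinetic resolution, a reaction established for α-aryl aryl ketones: the (R,R) catalyst sets the (R)-carbinol by recognising the anisyl ring, C-a epimerises through the enol under the amine, and the (R)-ketone is expected to be the matched enantiomer (Felkin–Anh arrangement with the ortho-substituted ring E anti to hydride), so that 7 should predominate and is freed from its C-a epimer on silica.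

Step 5
Reactants: 7 methyl 3-[(1R,2R)-1-[3,5-bis(triisopropylsilyloxy)phenyl]-2-hydroxy-2-(4-methoxyphenyl)ethyl]-4-methoxybenzoate; 8 1-bromo-3,5-dimethoxybenzene (3 equiv)
Product: 9 methyl 3-[(1R,2S)-2-(2-bromo-4,6-dimethoxyphenyl)-1-[3,5-bis(triisopropylsilyloxy)phenyl]-2-(4-methoxyphenyl)ethyl]-4-methoxybenzoate
Conditions: Bi(OTf)3 (10 mol %), CH2Cl2, −20 °C to rt
Reagents that add atoms: none
Why: Friedel–Crafts benzylation through the anisyl-stabilised cation at C-d, which 8 should attack with its carbon para to one methoxy group and ortho to bromine (the usual site of electrophilic substitution in this arene) and from the face anti to the ortho-methoxyphenyl ring E in the conformer whose C-a–H lies in the cation plane (1,2-induction by minimised allylic strain, reinforced by transient bridging of the ring E methoxy oxygen), giving (S) at C-d, while the in-plane C-a–H is poorly aligned for proton loss or hydride shift so that C-a should survive.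

Step 6
Reactants: 9 methyl 3-[(1R,2S)-2-(2-bromo-4,6-dimethoxyphenyl)-1-[3,5-bis(triisopropylsilyloxy)phenyl]-2-(4-methoxyphenyl)ethyl]-4-methoxybenzoate; 10 4-acetoxystyrene
Product: 11 methyl 3-[(1R,2S)-2-{2-[(E)-2-(4-acetoxyphenyl)ethenyl]-4,6-dimethoxyphenyl}-1-[3,5-bis(triisopropylsilyloxy)phenyl]-2-(4-methoxyphenyl)ethyl]-4-methoxybenzoate
Conditions: Pd2(dba)3 (2.5 mol %), [(t-Bu)3PH]BF4 (10 mol %), Cy2NMe, 1,4-dioxane, 90 °C
Reagents that add atoms: none
Why: Mizoroki–Heck coupling of the hindered, electron-rich aryl bromide with a styrene under a bulky trialkylphosphine should give the (E)-stilbene by β-arylation and syn β-hydride elimination, leaving silyl ethers, acetate and ester untouched.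

Step 7
Reactants: 11 methyl 3-[(1R,2S)-2-{2-[(E)-2-(4-acetoxyphenyl)ethenyl]-4,6-dimethoxyphenyl}-1-[3,5-bis(triisopropylsilyloxy)phenyl]-2-(4-methoxyphenyl)ethyl]-4-methoxybenzoate
Product: 12 methyl 3-[(1R,2S)-1-(3,5-dihydroxyphenyl)-2-{2-[(E)-2-(4-hydroxyphenyl)ethenyl]-4,6-dimethoxyphenyl}-2-(4-methoxyphenyl)ethyl]-4-methoxybenzoate
Conditions: TBAF (3 equiv), THF/MeOH (10:1), 0 °C, argon; aq NH4Cl
Reagents that add atoms: none
Why: Fluoride cleaves both aryl silyl ethers (desilylation) and, with methanol, the phenyl acetate (transesterification), which should expose exactly the resorcinol of ring A and the 4-hydroxystilbene while the aryl methyl ethers and the ester stay.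

Step 8
Reactants: 12 methyl 3-[(1R,2S)-1-(3,5-dihydroxyphenyl)-2-{2-[(E)-2-(4-hydroxyphenyl)ethenyl]-4,6-dimethoxyphenyl}-2-(4-methoxyphenyl)ethyl]-4-methoxybenzoate
Product: 14 ring-closed methyl ester (cycloheptadiene fused to a trans-dihydrobenzofuran; C-a R; C-d S; C-f S; C-g S; free phenols on rings A and C; methyl ethers on rings B D E; CO2Me on ring E), via p-quinone methide 13 (not isolated)
Conditions: laccase (Trametes versicolor), air, acetone/NaOAc buffer pH 5.0 (1:1), 0.5 mM in 12, 25 °C
Reagents that add atoms: none
Why: Proposed new method: the oxidase should remove one electron and a proton from the ring C phenol only (the resorcinol and the anisole rings lie beyond its potential); the phenoxyl radical is delocalised as a quinone methide radical onto C-f, C-f bonds to the ortho carbon of ring A (radical addition followed by a second one-electron oxidation and proton loss, or radical–radical coupling after hydrogen transfer from the resorcinol), tautomerisation restores ring A and leaves p-quinone methide 13, and the adjacent ring A hydroxyl adds to its exocyclic C-g. The closest known reaction is the peroxidase-, laccase- or FeCl3-mediated dimerisation of resveratrol to ε-viniferin, where the same stilbene carbon–resorcinol ortho carbon bond and the same oxa-Michael closure arise between two molecules; the intramolecular version that closes a seven-membered ring is not described. The cycloheptadiene closes by ortho attack on the arene, formally 7-exo with respect to the enolic C=C of the resorcinol, and the dihydrofuran by 5-exo-trig 1,6-oxa-Michael addition. C-f is set in the C–C bond formation by the C-a/C-d pair, closure being expected over the face of ring A that keeps rings E and D pseudo-equatorial and trans on the forming cycloheptadiene, which gives (S); C-g follows from C-f because the phenol adds to the quinone methide so that ring C ends trans to ring B on the furan, the kinetic and thermodynamic outcome of such couplings. The step needs intramolecular carbon–carbon coupling to outrun stilbene–stilbene dimerisation and C–O coupling: the tether brings only the two ortho carbons of ring A (equivalent by rotation) within reach of C-f, attack by oxygen would need a nine-membered ring, rings B, D and E are capped as methyl ethers, and high dilution with slow enzymatic radical generation should keep bimolecular coupling down.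

Step 9
Reactants: 14 ring-closed methyl ester
Product: 15 benzylic alcohol (CH2OH in place of CO2Me of 14; stereocentres unchanged)
Conditions: i-Bu2AlH (6 equiv), CH2Cl2/THF, −78 to 0 °C; aq potassium sodium tartrate
Reagents that add atoms: none
Why: Hydride reduction of the methyl benzoate to the benzylic alcohol with i-Bu2AlH (ester reduction), the two free phenols only consuming extra hydride as aluminium phenoxides.

Step 10
Reactants: 15 benzylic alcohol
Product: 16 aldehyde (vitisinol B with rings B, D and E still as methyl ethers)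
Conditions: MnO2 (activated, 15 equiv), acetone/CH2Cl2, rt
Reagents that add atoms: none
Why: MnO2 oxidation of the electron-rich 4-methoxybenzylic alcohol to the aldehyde (benzylic alcohol oxidation) should stop at the aldehyde and leave the phenols and the benzylic stereocentres alone at room temperature.

Step 11
Reactants: 16 aldehyde
Product: 17 vitisinol B
Conditions: BBr3 (12 equiv), CH2Cl2, −78 to 0 °C; then MeOH, H2O
Reagents that add atoms: none
Why: BBr3 cleavage of the four aryl methyl ethers (Lewis-acid ether cleavage via aryloxyboranes), a deprotection in use on permethylated oligostilbenes that hold dihydrobenzofurans; low temperature and short contact should protect the benzylic C-g–O bond, which would in any case re-close to the more stable trans furan, and the aldehyde is regenerated on hydrolysis.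

**Compound list**
1 | 5-bromoresorcinol | Oc1cc(O)cc(Br)c1 | starting material
2 | 1-bromo-3,5-bis(triisopropylsilyloxy)benzene | CC(C)[Si](Oc1cc(Br)cc(O[Si](C(C)C)(C(C)C)C(C)C)c1)(C(C)C)C(C)C | intermediate
3 | 4′-methoxyacetophenone | CC(=O)c1ccc(OC)cc1 | starting material
4 | methyl 3-bromo-4-methoxybenzoate | COC(=O)c1ccc(OC)c(Br)c1 | starting material
5 | methyl 4-methoxy-3-[2-(4-methoxyphenyl)-2-oxoethyl]benzoate | COC(=O)c1ccc(OC)c(CC(=O)c2ccc(OC)cc2)c1 | intermediate
6 | methyl 3-[1-[3,5-bis(triisopropylsilyloxy)phenyl]-2-(4-methoxyphenyl)-2-oxoethyl]-4-methoxybenzoate (racemic) | COC(=O)c1ccc(OC)c(C(c2cc(O[Si](C(C)C)(C(C)C)C(C)C)cc(O[Si](C(C)C)(C(C)C)C(C)C)c2)C(=O)c2ccc(OC)cc2)c1 | intermediate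
7 | methyl 3-[(1R,2R)-1-[3,5-bis(triisopropylsilyloxy)phenyl]-2-hydroxy-2-(4-methoxyphenyl)ethyl]-4-methoxybenzoate | COC(=O)c1ccc(OC)c([C@@H](c2cc(O[Si](C(C)C)(C(C)C)C(C)C)cc(O[Si](C(C)C)(C(C)C)C(C)C)c2)[C@@H](O)c2ccc(OC)cc2)c1 | intermediate
8 | 1-bromo-3,5-dimethoxybenzene | COc1cc(Br)cc(OC)c1 | starting material
9 | methyl 3-[(1R,2S)-2-(2-bromo-4,6-dimethoxyphenyl)-1-[3,5-bis(triisopropylsilyloxy)phenyl]-2-(4-methoxyphenyl)ethyl]-4-methoxybenzoate | COC(=O)c1ccc(OC)c([C@@H](c3cc(O[Si](C(C)C)(C(C)C)C(C)C)cc(O[Si](C(C)C)(C(C)C)C(C)C)c3)[C@@H](c2ccc(OC)cc2)c2c(Br)cc(OC)cc2OC)c1 | intermediate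
10 | 4-acetoxystyrene | CC(=O)Oc1ccc(C=C)cc1 | starting material
11 | methyl 3-[(1R,2S)-2-{2-[(E)-2-(4-acetoxyphenyl)ethenyl]-4,6-dimethoxyphenyl}-1-[3,5-bis(triisopropylsilyloxy)phenyl]-2-(4-methoxyphenyl)ethyl]-4-methoxybenzoate | COC(=O)c1ccc(OC)c([C@@H](c3cc(O[Si](C(C)C)(C(C)C)C(C)C)cc(O[Si](C(C)C)(C(C)C)C(C)C)c3)[C@@H](c2ccc(OC)cc2)c2c(/C=C/c4ccc(OC(C)=O)cc4)cc(OC)cc2OC)c1 | intermediate
12 | methyl 3-[(1R,2S)-1-(3,5-dihydroxyphenyl)-2-{2-[(E)-2-(4-hydroxyphenyl)ethenyl]-4,6-dimethoxyphenyl}-2-(4-methoxyphenyl)ethyl]-4-methoxybenzoate (precursor of the key step) | COC(=O)c1ccc(OC)c([C@@H](c3cc(O)cc(O)c3)[C@@H](c2ccc(OC)cc2)c2c(/C=C/c4ccc(O)cc4)cc(OC)cc2OC)c1 | intermediate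
13 | p-quinone methide: cycloheptadiene closed (C-a R, C-d S, C-f S), ring A resorcinol free, C-g as exocyclic methine of a 4-oxocyclohexa-2,5-dienylidene | COC(=O)c1ccc(OC)c([C@H]2c3cc(O)cc(O)c3[C@H](c3cc(OC)cc(OC)c3[C@@H]2c2ccc(OC)cc2)C=C2C=CC(=O)C=C2)c1 | intermediate
14 | ring-closed methyl ester: cycloheptadiene fused to trans-dihydrobenzofuran (C-a R, C-d S, C-f S, C-g S), free phenols on rings A and C, methyl ethers on rings B, D and E (product of the key step) | COC(=O)c1ccc(OC)c([C@H]2c3cc(O)cc4c3[C@H](c3cc(OC)cc(OC)c3[C@@H]2c2ccc(OC)cc2)[C@@H](c2ccc(O)cc2)O4)c1 | intermediate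
15 | benzylic alcohol corresponding to 14 (CH2OH on ring E) | OCc1ccc(OC)c([C@H]2c3cc(O)cc4c3[C@H](c3cc(OC)cc(OC)c3[C@@H]2c2ccc(OC)cc2)[C@@H](c2ccc(O)cc2)O4)c1 | intermediate
16 | aldehyde corresponding to 14 (CHO on ring E; vitisinol B tetramethyl ether) | O=Cc1ccc(OC)c([C@H]2c3cc(O)cc4c3[C@H](c3cc(OC)cc(OC)c3[C@@H]2c2ccc(OC)cc2)[C@@H](c2ccc(O)cc2)O4)c1 | intermediate
17 | vitisinol B | O=Cc1ccc(O)c([C@H]2c3cc(O)cc4c3[C@H](c3cc(O)cc(O)c3[C@@H]2c2ccc(O)cc2)[C@@H](c2ccc(O)cc2)O4)c1 | target

**Step count**
Total: 11 steps. Longest linear sequence: 10 steps (steps 2–11, from 3 and 4); step 1 is a one-step branch that joins at step 3.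

**Steps most likely to fail, with fallbacks**

Step 8 (proposed new method). The risk is that bimolecular stilbene–stilbene coupling or further oxidation outruns the seven-membered closure, or that closure takes place over the other face of ring A and gives the C-f epimer. The fallback builds the same two bonds by polar, known steps under reagent control; it sets out from 11 and returns at 14. Shi epoxidation of the stilbene in 11 with the enantiomer of the D-fructose-derived Shi ketone and KHSO5 in NaHCO3-buffered MeCN/H2O at 0 °C should give the (2S,3S)-epoxide F1, the oxidant choosing the alkene face. BF3·OEt2 in CH2Cl2 at −78 °C then triggers an epoxy-arene Friedel–Crafts cyclisation: the silylated ring A opens the epoxide at C-f with inversion (7-exo; the 8-endo alternative at C-g is disfavoured and the acetoxy group damps ionisation there), giving the ring-closed carbinol F2 with (S) at C-f. TBAF in THF/MeOH frees the three phenols to give the triol F3. Catalytic PPTS in CH2Cl2 ionises the 4-hydroxybenzylic alcohol to the same p-quinone methide 13, which the ring A hydroxyl closes to the trans furan of 14.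

Step 5. The risk is poor facial selectivity in the attack of the arene on the open cation, attack at the carbon between the two methoxy groups, or proton loss or hydride shift in the cation that erases C-a. The fallback passes the cation through a cyclic ether so that the arene enters by ring opening anti to oxygen; it sets out from 7 and returns at 9. TsOH·H2O (1.1 equiv) in 1,2-dichloroethane at 60 °C lets the ortho-methoxy oxygen of ring E capture the C-d cation, and the oxonium ion is demethylated by tosylate. This should give the trans-dihydrobenzofuran F4, trans being reached by reversible ring opening. Bi(OTf)3 (20 mol %) with 8 in CH2Cl2 at 0 °C opens the benzylic C–O bond with the arene arriving anti to the departing phenoxide, which gives the phenol F5 with the (1R,2S) configuration. CH3I and K2CO3 in acetone re-methylate the phenol to 9.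

Step 4. The risk is weak discrimination between the interconverting ketone enantiomers, or α-epimerisation too slow to feed the matched one, so that C-a is not enriched. The fallback gives up the dynamic resolution for a static, stereodivergent reduction with recycling; it sets out from 6 and returns at 7. Base-free hydrogenation with RuH(η1-BH4)[(S)-xylbinap][(S,S)-dpen] under H2 in i-PrOH at 25 °C reduces both ketone enantiomers without enolisation to (R)-carbinols. This gives 7 together with its C-a epimer, the (1S,2R)-alcohol F6, and the two diastereomers are separated on silica. F6 is oxidised with Dess–Martin periodinane back to 6 and resubmitted.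

**Further compounds**
F1 | step 8 | methyl 3-[(1R,2S)-2-{2-[(2S,3S)-3-(4-acetoxyphenyl)oxiran-2-yl]-4,6-dimethoxyphenyl}-1-[3,5-bis(triisopropylsilyloxy)phenyl]-2-(4-methoxyphenyl)ethyl]-4-methoxybenzoate | COC(=O)c1ccc(OC)c([C@@H](c3cc(O[Si](C(C)C)(C(C)C)C(C)C)cc(O[Si](C(C)C)(C(C)C)C(C)C)c3)[C@@H](c2ccc(OC)cc2)c2c([C@@H]3O[C@H]3c4ccc(OC(C)=O)cc4)cc(OC)cc2OC)c1
F2 | step 8 | ring-closed carbinol: cycloheptadiene (C-a R, C-d S, C-f S) with an (R)-(4-acetoxyphenyl)hydroxymethyl group on C-f, ring A as bis(triisopropylsilyl) ether | COC(=O)c1ccc(OC)c([C@H]2c3cc(O[Si](C(C)C)(C(C)C)C(C)C)cc(O[Si](C(C)C)(C(C)C)C(C)C)c3[C@H](c3cc(OC)cc(OC)c3[C@@H]2c2ccc(OC)cc2)[C@@H](O)c2ccc(OC(C)=O)cc2)c1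
F3 | step 8 | triol: as F2 with the ring A resorcinol and the ring C phenol free | COC(=O)c1ccc(OC)c([C@H]2c3cc(O)cc(O)c3[C@H](c3cc(OC)cc(OC)c3[C@@H]2c2ccc(OC)cc2)[C@@H](O)c2ccc(O)cc2)c1
F4 | step 5 | methyl (2R,3R)-3-[3,5-bis(triisopropylsilyloxy)phenyl]-2-(4-methoxyphenyl)-2,3-dihydro-1-benzofuran-5-carboxylate | COC(=O)c1ccc2O[C@@H](c3ccc(OC)cc3)[C@H](c3cc(O[Si](C(C)C)(C(C)C)C(C)C)cc(O[Si](C(C)C)(C(C)C)C(C)C)c3)c2c1
F5 | step 5 | methyl 3-[(1R,2S)-2-(2-bromo-4,6-dimethoxyphenyl)-1-[3,5-bis(triisopropylsilyloxy)phenyl]-2-(4-methoxyphenyl)ethyl]-4-hydroxybenzoate | COC(=O)c1ccc(O)c([C@@H](c3cc(O[Si](C(C)C)(C(C)C)C(C)C)cc(O[Si](C(C)C)(C(C)C)C(C)C)c3)[C@@H](c2ccc(OC)cc2)c2c(Br)cc(OC)cc2OC)c1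
F6 | step 4 | methyl 3-[(1S,2R)-1-[3,5-bis(triisopropylsilyloxy)phenyl]-2-hydroxy-2-(4-methoxyphenyl)ethyl]-4-methoxybenzoate | COC(=O)c1ccc(OC)c([C@H](c2cc(O[Si](C(C)C)(C(C)C)C(C)C)cc(O[Si](C(C)C)(C(C)C)C(C)C)c2)[C@@H](O)c2ccc(OC)cc2)c1
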